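**Retrosynthetic overview**

- Locants used here: C1 = tertiary carbinol carbon shared by the cyclopentane and azepane rings; C2–C4 = azepane CH2 chain (C2 on C1, C4 on N5); C6 = piperidine CH bearing the 1-hydroxypropyl group (carbinol C1''); C10 = N–CH shared by piperidine and azepane; C11 (CH), C12 (CHMe), C13 (CHOH) and the spiro carbon C14 (= C5' of the tetronate O1'–C5') complete the cyclopentane.
- Enabling feature: C1 carries one oxygen and three carbons, so it is a masked carboxyl carbon, and its gamma carbon C13 carries oxygen; C1–C11–C12–C13–O is therefore a latent gamma-butyrolactone. The spiro carbon C14 is the nucleophilic C5' of a methyl tetronate, flanked by the two carbinol carbons C1 and C13.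
- Disconnections: C14–C13 (intramolecular vinylogous aldol, cyclopentane last); C1–C14 and C1–C2 in one flask (the lactone carbonyl C1 first takes the N-tethered C2 carbanion, closing the azepane, then the tetronate); N5–C4 (acrolein); N5–C10 and C10–C11 (lactone enolate + N-acyl lactam, then reductive cyclisation); C6–C1'' (Henry).
- Ring order: piperidine (as lactam, re-closed by iminium reduction) → azepane (key step) → cyclopentane with the spiro tetronate; C13 is adjusted at the end by oxidation and hydroxyl-directed reduction.

Key step: step 10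

Remark: 2 and 17 are taken as purchasable; each is otherwise one known step away (methyl 5-bromopentanoate + NaNO2; 3-methyltetronic acid + Me2SO4).

Remark: 10 (lactone C3, keto/enol), 21 and 22 (C14–H) and 23 (C13) are carried as epimer mixtures that converge later, so their SMILES leave these centres open; 22 is expected to rest mainly as the lactol formed with the C1 hydroxyl.

**Step 1**
Reactants: 1 propanal; 2 methyl 5-nitropentanoate
Product: 3 methyl (5R,6R)-6-hydroxy-5-nitrooctanoate
Conditions: LaLi3[(S)-6,6'-bis((triethylsilyl)ethynyl)-1,1'-binaphthalene-2,2'-diolate]3 (3 mol %), THF, −40 °C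
Reagents that add atoms: none
Why: A syn-selective catalytic asymmetric Henry (nitroaldol) reaction should give the syn nitro alcohol, with both new stereocentres (C6 and C1'' of the target) set by the chiral lanthanum–lithium binaphthoxide; the (S) series is expected to give the (5R,6R) adduct.

**Step 2**
Reactants: 3 methyl (5R,6R)-6-hydroxy-5-nitrooctanoate
Product: 5 (6R)-6-[(1R)-1-hydroxypropyl]piperidin-2-one, via amino ester 4 (not isolated)
Conditions: H2 (3 atm), Raney Ni, MeOH, rt; then 60 °C
Reagents that add atoms: none
Why: Neutral hydrogenation of the nitro group gives the delta-amino ester, which should lactamise to the six-membered lactam without touching either stereocentre (nitro reduction/lactamisation).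

**Step 3**
Reactants: 5 (6R)-6-[(1R)-1-hydroxypropyl]piperidin-2-one
Product: 6 (6R)-6-[(1R)-1-[(tert-butyldimethylsilyl)oxy]propyl]piperidin-2-one
Conditions: TBSCl, imidazole, DMF, rt
Reagents that add atoms: tert-butyldimethylsilyl chloride, CC(C)(C)[Si](C)(C)Cl
Why: Standard silyl ether protection of the secondary alcohol leaves the lactam N–H free for the next step.

**Step 4**
Reactants: 6 silyl ether lactam
Product: 7 benzyl (2R)-2-[(1R)-1-[(tert-butyldimethylsilyl)oxy]propyl]-6-oxopiperidine-1-carboxylate
Conditions: n-BuLi, THF, −78 °C; then CbzCl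
Reagents that add atoms: benzyl chloroformate, O=C(Cl)OCc1ccccc1
Why: N-Acylation of the lithiated lactam (carbamate formation) turns the ring carbonyl into an acylating centre for an ester enolate.

**Step 5**
Reactants: 8 4-methylfuran-2(5H)-one
Product: 9 (4S)-4-methyldihydrofuran-2(3H)-one
Conditions: H2 (50 atm), Ru(OAc)2(BINAP) (antipode chosen to give the (S)-lactone), MeOH, 50 °C
Reagents that add atoms: none
Why: Asymmetric hydrogenation of the butenolide C=C with a BINAP ruthenium diacetate catalyst should set the methyl-bearing stereocentre (C12) under catalyst control.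

**Step 6**
Reactants: 7 N-Cbz lactam; 9 (4S)-4-methyldihydrofuran-2(3H)-one
Product: 10 benzyl N-[(3R,4R)-3-[(tert-butyldimethylsilyl)oxy]-8-[(4S)-4-methyl-2-oxotetrahydrofuran-3-yl]-8-oxooctan-4-yl]carbamate
Conditions: 9 (2.2 equiv), LiN(SiMe3)2 (2.2 equiv), THF, −78 °C; then 7; NH4Cl
Reagents that add atoms: none
Why: Crossed Claisen-type C-acylation of the lactone lithium enolate by the N-acyl lactam, with ring opening to the carbamate anion, should forge C10–C11; the configuration at C11 does not matter here because the beta-keto lactone is enolised.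

**Step 7**
Reactants: 10 beta-keto lactone carbamate
Product: 12 (3R,4S)-3-[(2S,6R)-6-[(1R)-1-[(tert-butyldimethylsilyl)oxy]propyl]piperidin-2-yl]-4-methyldihydrofuran-2(3H)-one, via enamino lactone 11 (not isolated)
Conditions: H2 (1 atm), Pd/C, MeOH, rt; filter; then NaBH(OAc)3, AcOH, MeCN, 0 °C
Reagents that add atoms: none
Why: Hydrogenolysis of the Cbz group lets the amine condense with the beta-keto lactone to the cyclic vinylogous carbamate 11, and its ionic reduction (C-protonation to the iminium ion, then axial hydride delivery) should give the 2,6-cis piperidine at C10, while the epimerisable lactone alpha-carbon C11 settles trans to the C12 methyl.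

**Step 8**
Reactants: 12 piperidinyl lactone; 13 acrolein
Product: 15 (3R,4S)-3-[(2S,6R)-6-[(1R)-1-[(tert-butyldimethylsilyl)oxy]propyl]-1-(3-hydroxypropyl)piperidin-2-yl]-4-methyldihydrofuran-2(3H)-one, via amino aldehyde 14 (not isolated)
Conditions: 13 (1.5 equiv), MeOH, 0 °C; then NaBH4, 0 °C
Reagents that add atoms: none
Why: Aza-Michael addition of the hindered secondary amine to acrolein, followed by in situ borohydride reduction of the beta-amino aldehyde, installs C4–C2 on nitrogen under conditions mild enough for the lactone.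

**Step 9**
Reactants: 15 N-(3-hydroxypropyl) amino lactone
Product: 16 (3R,4S)-3-[(2S,6R)-6-[(1R)-1-[(tert-butyldimethylsilyl)oxy]propyl]-1-(3-iodopropyl)piperidin-2-yl]-4-methyldihydrofuran-2(3H)-one
Conditions: PPh3, I2, imidazole, CH2Cl2, 0 °C; used at once
Reagents that add atoms: iodine, II
Why: Appel iodination converts the primary alcohol into the primary iodide needed for halogen–lithium exchange, and the hindered nitrogen should be slow to quaternise.

**Step 10**
Reactants: 16 N-(3-iodopropyl) amino lactone; 17 4-methoxy-3-methylfuran-2(5H)-one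
Product: 21 azepane-closed tetronate diol (1S,6R,10S,11R,12S,1''R), via alkyllithium 18 (not isolated), via azepanone lithium alkoxide 19 (not isolated), via lithium dienolate 20 (not isolated)
Conditions: t-BuLi (2.1 equiv), Et2O–pentane, −78 °C, then −78 → −10 °C; recool to −78 °C and add 20 [from 17 (3 equiv), LiN(i-Pr)2, THF, −78 °C]; AcOH, −78 °C
Reagents that add atoms: none
Why: Iodine–lithium exchange gives the primary alkyllithium 18, whose C2 attacks the lactone carbonyl C1 in a nucleophilic acyl substitution; on warming the lithium lactolate opens to the azepan-4-one 19 with the C13 oxygen released as the alkoxide, and the tetronate dienolate 20 then adds through C5' (= C14) to the new ketone in a vinylogous aldol reaction. The closest known reaction types are the halogen–lithium exchange-initiated intramolecular acylation of iodoalkyl esters (Parham-type cyclisation) and the vinylogous aldol addition of lithiated methyl tetronates to carbonyl compounds, here run in one flask on the same carbon. The only ring closed is the azepane, by 7-exo-trig attack of C2 on C1 with the lactone C–O bond as internal leaving group. The one new stereocentre that matters, C1, is set in the second event by the resident C11 centre: the dienolate should approach the seven-membered ketone anti to the alpha-branch on C11, which places the tetronate trans to that branch and the hydroxyl cis to it, while C14–H forms as a mixture that is erased in step 12. The step needs the alkyllithium to acylate faster than it is protonated or deprotonates C11–H, which the intramolecular arrangement and the five-membered N–Li chelate of the gamma-amino alkyllithium should secure, and it needs the weakly basic dienolate to add and not revert, which the low temperature and the cold acidic quench should secure.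

**Step 11**
Reactants: 21 azepane-closed tetronate diol
Product: 22 aldehyde (C13 = CHO; in equilibrium with the lactol)
Conditions: Dess–Martin periodinane, NaHCO3, CH2Cl2, 0 °C
Reagents that add atoms: none
Why: Dess–Martin oxidation of the primary alcohol should give the aldehyde, which is expected to rest as the five-membered lactol with the tertiary C1 hydroxyl and so shields the epimerisable C12 centre.

**Step 12**
Reactants: 22 aldehyde
Product: 23 spirocyclic diol (C13 epimers)
Conditions: LiN(SiMe3)2 (2.3 equiv), THF, −78 → −40 °C; NH4Cl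
Reagents that add atoms: none
Why: Double deprotonation gives the lithium alkoxide–dienolate, and an intramolecular vinylogous aldol addition of C14 to the aldehyde C13 (5-exo-trig) should close the cyclopentane; aggregation of the C1 alkoxide with the lithium on the furanolate oxygen flank fixes the rotamer so that O1' ends cis to the C1 oxygen, which sets the spiro centre C14, and the dianion cannot undergo retro-aldol cleavage.

**Step 13**
Reactants: 23 spirocyclic diol
Product: 24 C13 ketone
Conditions: Dess–Martin periodinane, NaHCO3, CH2Cl2, rt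
Reagents that add atoms: none
Why: Dess–Martin oxidation of the secondary carbinol (the tertiary alcohol is inert) converges both C13 epimers on one beta-hydroxy ketone.

**Step 14**
Reactants: 24 C13 ketone
Product: 25 silyl ether of the target
Conditions: Me4NBH(OAc)3, AcOH, MeCN, −30 °C
Reagents that add atoms: none
Why: In this hydroxyl-directed (Evans–Saksena) reduction the borohydride bound to the C1 oxygen delivers hydride intramolecularly to the same face of C13, so the new hydroxyl should form anti to the C1 hydroxyl, on the face of the C12 methyl.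

**Step 15**
Reactants: 25 silyl ether of the target
Product: 26 CNP0267781.1
Conditions: HF·pyridine, pyridine, THF, 0 °C → rt
Reagents that add atoms: none
Why: Fluoride-mediated desilylation under mildly acidic conditions frees the side-chain alcohol without exposing the tertiary aldol-type carbinol to base.

**Compound list**

1 | propanal | CCC=O | starting material
2 | methyl 5-nitropentanoate | COC(=O)CCCC[N+](=O)[O-] | starting material
3 | methyl (5R,6R)-6-hydroxy-5-nitrooctanoate | CC[C@@H](O)[C@H]([N+](=O)[O-])CCCC(=O)OC | intermediate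
4 | methyl (5R,6R)-5-amino-6-hydroxyoctanoate (not isolated) | CC[C@@H](O)[C@H](N)CCCC(=O)OC | intermediate
5 | (6R)-6-[(1R)-1-hydroxypropyl]piperidin-2-one | CC[C@@H](O)[C@H]1CCCC(=O)N1 | intermediate
6 | (6R)-6-[(1R)-1-[(tert-butyldimethylsilyl)oxy]propyl]piperidin-2-one | CC[C@@H](O[Si](C)(C)C(C)(C)C)[C@H]1CCCC(=O)N1 | intermediate
7 | benzyl (2R)-2-[(1R)-1-[(tert-butyldimethylsilyl)oxy]propyl]-6-oxopiperidine-1-carboxylate | CC[C@@H](O[Si](C)(C)C(C)(C)C)[C@H]1CCCC(=O)N1C(=O)OCc2ccccc2 | intermediate
8 | 4-methylfuran-2(5H)-one | CC1=CC(=O)OC1 | starting material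
9 | (4S)-4-methyldihydrofuran-2(3H)-one | C[C@H]1CC(=O)OC1 | intermediate
10 | benzyl N-[(3R,4R)-3-[(tert-butyldimethylsilyl)oxy]-8-[(4S)-4-methyl-2-oxotetrahydrofuran-3-yl]-8-oxooctan-4-yl]carbamate (lactone C3 not fixed) | CC[C@@H](O[Si](C)(C)C(C)(C)C)[C@H](NC(=O)OCc1ccccc1)CCCC(=O)C2C(=O)OC[C@H]2C | intermediate
11 | (3Z,4S)-3-[(6R)-6-[(1R)-1-[(tert-butyldimethylsilyl)oxy]propyl]piperidin-2-ylidene]-4-methyldihydrofuran-2(3H)-one (not isolated) | CC[C@@H](O[Si](C)(C)C(C)(C)C)[C@H]1CCC/C(N1)=C2/C(=O)OC[C@H]2C | intermediate
12 | (3R,4S)-3-[(2S,6R)-6-[(1R)-1-[(tert-butyldimethylsilyl)oxy]propyl]piperidin-2-yl]-4-methyldihydrofuran-2(3H)-one | CC[C@@H](O[Si](C)(C)C(C)(C)C)[C@H]1CCC[C@H](N1)[C@@H]2C(=O)OC[C@H]2C | intermediate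
13 | acrolein (prop-2-enal) | C=CC=O | starting material
14 | 3-[(2R,6S)-2-[(1R)-1-[(tert-butyldimethylsilyl)oxy]propyl]-6-[(3R,4S)-4-methyl-2-oxotetrahydrofuran-3-yl]piperidin-1-yl]propanal (not isolated) | CC[C@@H](O[Si](C)(C)C(C)(C)C)[C@H]1CCC[C@H](N1CCC=O)[C@@H]2C(=O)OC[C@H]2C | intermediate
15 | (3R,4S)-3-[(2S,6R)-6-[(1R)-1-[(tert-butyldimethylsilyl)oxy]propyl]-1-(3-hydroxypropyl)piperidin-2-yl]-4-methyldihydrofuran-2(3H)-one | CC[C@@H](O[Si](C)(C)C(C)(C)C)[C@H]1CCC[C@H](N1CCCO)[C@@H]2C(=O)OC[C@H]2C | intermediate
16 | (3R,4S)-3-[(2S,6R)-6-[(1R)-1-[(tert-butyldimethylsilyl)oxy]propyl]-1-(3-iodopropyl)piperidin-2-yl]-4-methyldihydrofuran-2(3H)-one | CC[C@@H](O[Si](C)(C)C(C)(C)C)[C@H]1CCC[C@H](N1CCCI)[C@@H]2C(=O)OC[C@H]2C | intermediate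
17 | 4-methoxy-3-methylfuran-2(5H)-one | COC1=C(C)C(=O)OC1 | starting material
18 | N-(3-lithiopropyl) analogue of 16 (not isolated) | CC[C@@H](O[Si](C)(C)C(C)(C)C)[C@H]1CCC[C@H](N1CCC[Li])[C@@H]2C(=O)OC[C@H]2C | intermediate
19 | piperidine-fused azepan-4-one (C1 ketone; 6R,10S,11R) with 6-[(1R)-1-(TBSO)propyl] and 11-[(2S)-1-(lithiooxy)propan-2-yl] groups (not isolated) | CC[C@@H](O[Si](C)(C)C(C)(C)C)[C@H]1CCC[C@H]2[C@@H]([C@H](C)CO[Li])C(=O)CCCN12 | intermediate
20 | lithium dienolate of 17 (2-lithiooxy-4-methoxy-3-methylfuran; not isolated) | COC1=COC(O[Li])=C1C | intermediate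
21 | (1S,6R,10S,11R)-piperidine-fused azepane with OH and the 4-methoxy-3-methyl-5-oxo-2,5-dihydrofuran-2-yl group on C1 (C14 epimers), the (2S)-1-hydroxypropan-2-yl group on C11 and the (1R)-1-(TBSO)propyl group on C6 | CC[C@@H](O[Si](C)(C)C(C)(C)C)[C@H]1CCC[C@H]2[C@@H]([C@H](C)CO)[C@](O)(C3OC(=O)C(C)=C3OC)CCCN12 | intermediate
22 | aldehyde corresponding to 21, with a (2S)-1-oxopropan-2-yl group on C11 (lactol with the C1 hydroxyl) | CC[C@@H](O[Si](C)(C)C(C)(C)C)[C@H]1CCC[C@H]2[C@@H]([C@H](C)C=O)[C@](O)(C3OC(=O)C(C)=C3OC)CCCN12 | intermediate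
23 | C1''-O-TBS ether of the target as a mixture of C13 epimers | CC[C@@H](O[Si](C)(C)C(C)(C)C)[C@H]1CCC[C@H]2[C@H]3[C@H](C)C(O)[C@@]4(OC(=O)C(C)=C4OC)[C@]3(O)CCCN12 | intermediate
24 | C13 ketone of the C1''-O-TBS ether of the target (1S,6R,10S,11R,12S,14R) | CC[C@@H](O[Si](C)(C)C(C)(C)C)[C@H]1CCC[C@H]2[C@H]3[C@H](C)C(=O)[C@@]4(OC(=O)C(C)=C4OC)[C@]3(O)CCCN12 | intermediate
25 | C1''-O-TBS ether of the target (1S,6R,10S,11R,12S,13S,14R,1''R) | CC[C@@H](O[Si](C)(C)C(C)(C)C)[C@H]1CCC[C@H]2[C@H]3[C@H](C)[C@H](O)[C@@]4(OC(=O)C(C)=C4OC)[C@]3(O)CCCN12 | intermediate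
26 | CNP0267781.1 | CC[C@@H](O)[C@H]1CCC[C@H]2[C@H]3[C@H](C)[C@H](O)[C@@]4(OC(=O)C(C)=C4OC)[C@]3(O)CCCN12 | target

**Totals**

Total step count: 15. Longest linear sequence: 14 steps (steps 1–4 and 6–15; step 5 is a one-step branch).

**Steps most likely to fail**

Step 10. The alkyllithium may be lost to proton transfer or deprotonation at C11, the lactolate may fail to open, and the dienolate addition may revert by retro-aldol or show poor facial selectivity at C1. The fallback separates the two events and makes both non-reversible. It sets out from 16: SmI2 with catalytic NiI2 in THF closes the azepane as a single-electron Barbier-type acyl substitution under non-basic conditions, and the hydroxy azepanone F1 is isolated. Separately, 17 is silylated (i-Pr3SiOTf, Et3N) to 2-(triisopropylsilyloxy)-4-methoxy-3-methylfuran F2, which is lithiated at C5 (s-BuLi, TMEDA) and added to F1 in the presence of CeCl3 to give the furyl carbinol F3. Buffered fluoride (Et3N·3HF) unveils the butenolide and returns the route to 21.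

Step 12. The tertiary aldolate may fragment by retro-aldol, the lactol may open too slowly, C12 may epimerise through the free aldehyde, or the facial selectivity at C14 may be poor. The fallback caps the tertiary hydroxyl. It sets out from 21: Et3SiOTf and 2,6-lutidine give the bis(triethylsilyl) ether F4; Swern oxidation converts the primary silyl ether directly into the aldehyde F5; LiN(SiMe3)2 (1.1 equiv, −78 °C) closes the ring from the mono-anion to the spirocyclic tertiary silyl ether F6; PPTS in MeOH removes the triethylsilyl group and returns the route to 23.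

Step 7. Hydride may capture the kinetically C-protonated iminium epimer, or the 2,6-cis selectivity may be incomplete, so that control over C10 and C11 is lost. The fallback replaces kinetic hydride control by thermodynamic control. It sets out from 11: unselective reduction (NaBH4, AcOH) gives the stereoisomer mixture F7, which is heated with DBU in toluene so that retro-aza-Michael and aza-Michael addition through the open-chain amino alkylidene lactone F8 (not isolated) equilibrate both centres; the 2,6-cis piperidine with the trans-disubstituted lactone, 12, is the expected thermodynamic sink, and the route continues from 12.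

Further compounds
F1 | step 10 | hydroxy azepanone: piperidine-fused azepan-4-one (6R,10S,11R) with 11-[(2S)-1-hydroxypropan-2-yl] and 6-[(1R)-1-(TBSO)propyl] groups | CC[C@@H](O[Si](C)(C)C(C)(C)C)[C@H]1CCC[C@H]2[C@@H]([C@H](C)CO)C(=O)CCCN12
F2 | step 10 | 2-(triisopropylsilyloxy)-4-methoxy-3-methylfuran | COc1coc(O[Si](C(C)C)(C(C)C)C(C)C)c1C
F3 | step 10 | furyl carbinol: analogue of 21 carrying the 3-methoxy-4-methyl-5-(triisopropylsilyloxy)furan-2-yl group on C1 | CC[C@@H](O[Si](C)(C)C(C)(C)C)[C@H]1CCC[C@H]2[C@@H]([C@H](C)CO)[C@](O)(c3oc(O[Si](C(C)C)(C(C)C)C(C)C)c(C)c3OC)CCCN12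
F4 | step 12 | bis(triethylsilyl) ether of 21 (tertiary C1–O and primary C13–O) | CC[C@@H](O[Si](C)(C)C(C)(C)C)[C@H]1CCC[C@H]2[C@@H]([C@H](C)CO[Si](CC)(CC)CC)[C@](O[Si](CC)(CC)CC)(C3OC(=O)C(C)=C3OC)CCCN12
F5 | step 12 | C1-O-triethylsilyl ether of aldehyde 22 | CC[C@@H](O[Si](C)(C)C(C)(C)C)[C@H]1CCC[C@H]2[C@@H]([C@H](C)C=O)[C@](O[Si](CC)(CC)CC)(C3OC(=O)C(C)=C3OC)CCCN12
F6 | step 12 | C1-O-triethylsilyl ether of spirocycle 23 | CC[C@@H](O[Si](C)(C)C(C)(C)C)[C@H]1CCC[C@H]2[C@H]3[C@H](C)C(O)[C@@]4(OC(=O)C(C)=C4OC)[C@]3(O[Si](CC)(CC)CC)CCCN12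
F7 | step 7 | stereoisomer mixture of 12 (piperidine C2 and lactone C3 not fixed) | CC[C@@H](O[Si](C)(C)C(C)(C)C)[C@H]1CCCC(N1)C2C(=O)OC[C@H]2C
F8 | step 7 | (3E,4S)-3-[(5R,6R)-5-amino-6-[(tert-butyldimethylsilyl)oxy]octylidene]-4-methyldihydrofuran-2(3H)-one | CC[C@@H](O[Si](C)(C)C(C)(C)C)[C@H](N)CCC/C=C1/C(=O)OC[C@H]1C
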